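**Assumptions**
- The presumed biosynthesis is taken to be the benzyl benzoate arene-oxide pathway of the Uvaria/Kaempferia cyclohexene oxides: arene dihydrodiol → 1,6-epoxide → opening by benzoate.
- The bromobenzene cis-dihydrodiol 1 is treated as a purchasable fermentation product; its price and current availability were not checked.

**Retrosynthetic overview**
1. Target 7 ⇐ anti-SN2′ opening of a 1,6-epoxide (5) by the neighbouring C3 benzoate through a cis-fused 1,3-dioxolan-2-ylium ion (6), then hydrolysis to the C4 ester.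
2. Epoxide 5 ⇐ hydroxyl-directed epoxidation of the trans-dihydrodiol dibenzoate 4 (a diene of the desoxypipoxide type).
3. Diene 4 ⇐ double Mitsunobu benzoylation of triol 2: the primary OH is esterified and the remote secondary OH is inverted (cis → trans diol).
4. Triol 2 ⇐ Stille hydroxymethylation of the dearomatised arene 1.
5. Ring order: the carbocycle is a bought dearomatised benzene; the oxirane forms first, then the dioxolanylium ring, both transiently in the last flask.

**Step 1**
Reactants: 1 (1S,2S)-3-bromocyclohexa-3,5-diene-1,2-diol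
Product: 2 (1S,2R)-3-(hydroxymethyl)cyclohexa-3,5-diene-1,2-diol
Conditions: Bu3SnCH2OH (1.3 equiv), Pd2(dba)3 (2.5 mol %), AsPh3 (20 mol %), CuI (10 mol %), degassed NMP, 45 °C, dark
Reagents that add atoms: (tributylstannyl)methanol, OC[Sn](CCCC)(CCCC)CCCC
Why: Kosugi–Migita–Stille hydroxymethylation of the vinyl bromide with selective transfer of the α-oxygenated CH2OH group runs under neutral conditions that the acid-labile cis-dihydrodiol should tolerate, and no stereocentre is touched (the C2 descriptor changes from S to R only because Br becomes C).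

**Step 2**
Reactants: 2 (1S,2R)-3-(hydroxymethyl)cyclohexa-3,5-diene-1,2-diol
Product: 4 [(5R,6R)-5-(benzoyloxy)-6-hydroxycyclohexa-1,3-dien-1-yl]methyl benzoate, via primary benzoate 3 (not isolated)
Conditions: BzOH (2.2 equiv), PPh3 (2.3 equiv), DIAD (2.3 equiv), THF, −30 → 0 °C
Reagents that add atoms: benzoic acid, OC(=O)c1ccccc1
Why: Mitsunobu reaction run twice in one flask, in which the primary allylic OH is esterified first (3) and then only the secondary carbinol remote from the ring substituent is activated and displaced by benzoate with SN2 inversion (the regiochemistry expected by analogy with 3-halo cis-dihydrodiols), turning the cis-diol into the (5R,6R)-trans-diol monoester while the flanked C6–OH stays free.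

**Step 3**
Reactants: 4 [(5R,6R)-5-(benzoyloxy)-6-hydroxycyclohexa-1,3-dien-1-yl]methyl benzoate
Product: 7 [(1S,2S,3S,4R)-4-(benzoyloxy)-1,2,3-trihydroxycyclohex-5-en-1-yl]methyl benzoate, via vinyl epoxide 5 (not isolated), via benzoxonium ion 6 (not isolated)
Conditions: VO(acac)2 (3 mol %), t-BuOOH (1.05 equiv), CH2Cl2, 0 °C; then CSA (10 mol %), H2O (2 equiv), MeCN, −20 → 0 °C
Reagents that add atoms: tert-butyl hydroperoxide, CC(C)(C)OO; water, O
Why: Proposed new method: the vanadium-alkoxide-directed epoxidation (known type) places the oxirane on the trisubstituted alkene cis to the free allylic OH and so sets C1; protonation of the allylic C6–O bond then lets the carbonyl oxygen of the C3 benzoate add 5-exo to C4 on its own face, anti to the departing oxirane oxygen (vinylogous neighbouring-group participation, anti-SN2′), which sets C4 cis to O3 and trans to the new tertiary OH; water opens the cis-fused ion 6 with preferred collapse to the pseudo-axial allylic C4 ester; the closest known reactions are the acid-promoted epoxy ester → acyloxonium (ortho ester) rearrangement and anti-SN2′ openings of cyclohexadiene monoepoxides.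

**Compound list**
1 | (1S,2S)-3-bromocyclohexa-3,5-diene-1,2-diol | O[C@H]1C=CC=C(Br)[C@H]1O | starting material
2 | (1S,2R)-3-(hydroxymethyl)cyclohexa-3,5-diene-1,2-diol | O[C@H]1C=CC=C(CO)[C@H]1O | intermediate
3 | [(5S,6R)-5,6-dihydroxycyclohexa-1,3-dien-1-yl]methyl benzoate | O[C@H]1C=CC=C(COC(=O)c2ccccc2)[C@H]1O | intermediate (not isolated)
4 | [(5R,6R)-5-(benzoyloxy)-6-hydroxycyclohexa-1,3-dien-1-yl]methyl benzoate (trans-diol; secondary OH next to the side-chain carbon) | O=C(c1ccccc1)O[C@@H]1C=CC=C(COC(=O)c2ccccc2)[C@H]1O | intermediate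
5 | [(1S,2S,3R,6R)-3-(benzoyloxy)-2-hydroxy-7-oxabicyclo[4.1.0]hept-4-en-1-yl]methyl benzoate (oxirane cis to the 2-OH, trans to the 3-OBz) | O=C(c1ccccc1)OC[C@@]12O[C@@H]1C=C[C@@H](OC(=O)c1ccccc1)[C@@H]2O | intermediate (not isolated)
6 | 2-phenyl-1,3-dioxolan-2-ylium ion cis-fused across C3–C4 of the cyclohex-5-ene, on the face opposite the C1 and C2 hydroxyls, carrying 1-OH, 1-CH2OBz and 2-OH (camphorsulfonate counter-ion) | O=C(OC[C@@]1(O)C=C[C@H]2OC(c3ccccc3)=[O+][C@H]2[C@@H]1O)c1ccccc1 | intermediate (not isolated)
7 | [(1S,2S,3S,4R)-4-(benzoyloxy)-1,2,3-trihydroxycyclohex-5-en-1-yl]methyl benzoate | O=C(OC[C@@]1(O)C=C[C@@H](OC(=O)c2ccccc2)[C@@H](O)[C@@H]1O)c1ccccc1 | target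

**Totals**
Total step count: 3. Longest linear sequence: 3 steps (1 → 2 → 4 → 7).

**Steps most likely to fail, with fallbacks**

Step 3 (highest risk). The side-chain benzoate could instead attack C6 through a six-membered acyloxonium ion, or water could add directly at C6; both give zeylenol-type 1,6-diols. The hydrolysis of 6 could also favour the 3-O-benzoyl isomer. The fallback sets out from 4 and comes back at 7. Photo-oxygenation of 4 (O2, TPP, hν, CH2Cl2, −20 °C) should add singlet oxygen [4+2] across the diene, syn to the free OH and anti to the ring benzoate, to give the endoperoxide [1-(benzoyloxymethyl)-8-(benzoyloxy)-7-hydroxy-2,3-dioxabicyclo[2.2.2]oct-5-ene, peroxide bridge cis to the 7-OH] F1. Thiourea in MeOH reduces the O–O bond to the cis-1,4-diol [(1S,2S,3R,4S)-3-(benzoyloxy)-1,2,4-trihydroxycyclohex-5-en-1-yl]methyl benzoate F2. Tf2O/pyridine (CH2Cl2, −40 °C) then activates the allylic secondary OH; the trans neighbouring benzoate displaces it with inversion to give the same ion 6, and added water delivers 7.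

Step 2. The dienyl alkoxyphosphonium ion may aromatise to a phenol or react SN2′, and the second Mitsunobu may not distinguish the two secondary alcohols. The fallback sets out from 2 and comes back at 4. BzCl (1.0 equiv) with 2,4,6-collidine (CH2Cl2, −40 °C) gives the primary benzoate 3, this time isolated. 1,1′-Sulfonyldiimidazole/DBU (THF, −20 °C) closes the cis-diol to the cyclic sulfate [(3aR,7aS)-2,2-dioxo-3a,7a-dihydro-1,3,2-benzodioxathiol-4-yl]methyl benzoate F3. Tetrabutylammonium benzoate (acetone, 0 °C) opens it with inversion at the allylic carbon remote from the side chain to give the sulfate monoester [(5R,6R)-5-(benzoyloxy)-6-(sulfooxy)cyclohexa-1,3-dien-1-yl]methyl benzoate F4. Catalytic H2SO4 with 1 equiv of water in THF (0 °C) hydrolyses this to 4.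

Step 1. The unprotected diene diol may dehydrate or dimerise before the slow sp3 transfer from tin takes place. The fallback sets out from 1 and comes back at 2. Pd-catalysed methoxycarbonylation (CO 1 atm, MeOH, Et3N, Pd(OAc)2/dppf, 50 °C) gives methyl (5S,6R)-5,6-dihydroxycyclohexa-1,3-diene-1-carboxylate F5. DIBAL-H (4 equiv, CH2Cl2, −78 °C) reduces the ester 1,2 to the allylic alcohol 2.

**Further compounds**
F1 | step 3 | 1-(benzoyloxymethyl)-8-(benzoyloxy)-7-hydroxy-2,3-dioxabicyclo[2.2.2]oct-5-ene (peroxide bridge cis to 7-OH, trans to 8-OBz) | O=C(OC[C@@]12OO[C@@H](C=C1)[C@@H](OC(=O)c1ccccc1)[C@@H]2O)c1ccccc1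
F2 | step 3 | [(1S,2S,3R,4S)-3-(benzoyloxy)-1,2,4-trihydroxycyclohex-5-en-1-yl]methyl benzoate | O=C(OC[C@@]1(O)C=C[C@H](O)[C@@H](OC(=O)c2ccccc2)[C@@H]1O)c1ccccc1
F3 | step 2 | [(3aR,7aS)-2,2-dioxo-3a,7a-dihydro-1,3,2-benzodioxathiol-4-yl]methyl benzoate | O=S1(=O)O[C@H]2C=CC=C(COC(=O)c3ccccc3)[C@H]2O1
F4 | step 2 | [(5R,6R)-5-(benzoyloxy)-6-(sulfooxy)cyclohexa-1,3-dien-1-yl]methyl benzoate | O=C(c1ccccc1)O[C@@H]1C=CC=C(COC(=O)c2ccccc2)[C@H]1OS(=O)(=O)O
F5 | step 1 | methyl (5S,6R)-5,6-dihydroxycyclohexa-1,3-diene-1-carboxylate | O[C@H]1C=CC=C(C(=O)OC)[C@H]1O
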